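**Plan**
- Retrosynthesis: the C1 carboxyl and the free O5–H are rejoined as an O5–C1 lactol, a 3,6-dihydro-2H-pyran ring that the target lacks. The oxirane goes back to an E C6=C7 alkene, and the chain is cut at C5–C6 and at C7–C8.
- Enabling feature: C1–C4 (carboxyl carbon, Z C2=C3, oxygenated C4) hold the four carbons and the oxidation pattern of a 2-substituted furan. O5 sits δ to C1, so the oxidised furan closes to the six-membered ring O5–C1–C2=C3–C4–C5, which holds C2=C3 cis.
- Forward order: C9–C12 hydroxy acid, then C7–C8 (acetylide on a Weinreb amide), then C5–C6 (alkenylzinc on furfural). The furan is then expanded to the pyranone ring, the oxirane ring is made, and the pyran ring is opened by oxidising its lactol.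
- Stereochemistry: C9 comes from (R)-2-hydroxypentanoic acid, the temporary C8 carbinol from a CBS reduction, and C5 from a (−)-MIB-catalysed addition. The temporary C1 centre follows the anomeric effect, C4 comes from Luche reduction on the ring followed by Mitsunobu inversion, and C6/C7 come from Sharpless epoxidation with D-(−)-DIPT matched to C8.

Key step: step 7

Assumption: atom labels C1–C12 follow the target acid in every intermediate. The two lactols of the route interconvert between anomers and are named and drawn as the trans (axial OH) anomer expected to dominate.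

**Step 1**
Reactants: 1 (R)-2-hydroxypentanoic acid
Product: 2 (2R)-2-hydroxy-N-methoxy-N-methylpentanamide
Conditions: MeNH(OMe)·HCl, EDC·HCl, 1-hydroxybenzotriazole (cat.), N-methylmorpholine, CH2Cl2, 0 °C → rt
Reagents that add atoms: N,O-dimethylhydroxylamine hydrochloride, CNOC.Cl
Why: Carbodiimide/1-hydroxybenzotriazole amide coupling (Weinreb amide formation) in which the amine outcompetes the secondary hydroxyl for the active ester, so the chiral-pool centre C9 is carried through untouched.

**Step 2**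
Reactants: 2 (2R)-2-hydroxy-N-methoxy-N-methylpentanamide
Product: 3 (2R)-2-(tert-butyldimethylsilyloxy)-N-methoxy-N-methylpentanamide
Conditions: TBSCl, imidazole, DMF, rt
Reagents that add atoms: tert-butyldimethylsilyl chloride, CC(C)(C)[Si](C)(C)Cl
Why: Imidazole-promoted silylation of a secondary alcohol, giving a TBS ether that tolerates the Grignard, borane, organozinc, NBS and titanium chemistry ahead.

**Step 3**
Reactants: 3 (2R)-2-(tert-butyldimethylsilyloxy)-N-methoxy-N-methylpentanamide; 4 ethynylmagnesium bromide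
Product: 5 (4R)-4-(tert-butyldimethylsilyloxy)hept-1-yn-3-one
Conditions: THF, −78 → 0 °C; poured into cold 1 M HCl
Reagents that add atoms: none
Why: Weinreb ketone synthesis forming C7–C8, in which the magnesium-chelated tetrahedral adduct blocks a second addition and the inverse quench into acid keeps the released N,O-dimethylhydroxylamine protonated so that it cannot add to the terminal ynone.

**Step 4**
Reactants: 5 (4R)-4-(tert-butyldimethylsilyloxy)hept-1-yn-3-one
Product: 6 (3S,4R)-4-(tert-butyldimethylsilyloxy)hept-1-yn-3-ol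
Conditions: (R)-Me-CBS [(R)-1-methyl-3,3-diphenyltetrahydro-1H,3H-pyrrolo[1,2-c][1,3,2]oxazaborole] (0.2 equiv), BH3·SMe2, THF, −30 °C; MeOH
Reagents that add atoms: none
Why: Corey–Bakshi–Shibata reduction under catalyst control, in which the slim ethynyl group acts as the small and the α-silyloxyalkyl group as the large substituent, so the (R)-oxazaborolidine–BH3 complex delivers hydride to the face that gives the 8S carbinol (8,9-anti) needed later for a matched epoxidation.

**Step 5**
Reactants: 6 (3S,4R)-4-(tert-butyldimethylsilyloxy)hept-1-yn-3-ol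
Product: 7 (3S,4R)-4-(tert-butyldimethylsilyloxy)-3-(triethylsilyloxy)hept-1-yne
Conditions: TESCl, imidazole, CH2Cl2, 0 °C
Reagents that add atoms: triethylsilyl chloride, CC[Si](Cl)(CC)CC
Why: Routine silylation, with TES chosen because it can later be cleaved in the presence of the C9 TBS ether.

**Step 6**
Reactants: 7 (3S,4R)-4-(tert-butyldimethylsilyloxy)-3-(triethylsilyloxy)hept-1-yne; 8 furan-2-carbaldehyde (furfural)
Product: 11 (1S,2E,4S,5R)-5-(tert-butyldimethylsilyloxy)-1-(furan-2-yl)-4-(triethylsilyloxy)oct-2-en-1-ol, via E-alkenyl(dicyclohexyl)borane 9 (not isolated), via E-alkenyl(methyl)zinc 10 (not isolated)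
Conditions: Cy2BH, toluene, 0 °C → rt; Me2Zn, (2S)-(−)-3-exo-morpholinoisoborneol [(−)-MIB] (10 mol %), −78 → −10 °C; 8, −10 °C; aq NH4Cl
Reagents that add atoms: none
Why: Catalytic asymmetric alkenylzinc addition forming C5–C6, in which syn-hydroboration fixes the E geometry, boron-to-zinc exchange retains it, and the (−)-MIB–zinc catalyst sends the alkenyl group to the Si face of furfural (the sense known for S-selective organozinc additions to aromatic aldehydes and furfural with amino-isoborneol ligands), so C5 is set independently of the remote C8/C9 centres.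

**Step 7**
Reactants: 11 (1S,2E,4S,5R)-5-(tert-butyldimethylsilyloxy)-1-(furan-2-yl)-4-(triethylsilyloxy)oct-2-en-1-ol
Product: 13 (2S,6R)-2-[(1E,3S,4R)-4-(tert-butyldimethylsilyloxy)-3-(triethylsilyloxy)hept-1-en-1-yl]-6-hydroxy-2H-pyran-3(6H)-one, via Z-keto-enal 12 (not isolated)
Conditions: NBS (1.05 equiv), NaHCO3, NaOAc, THF/H2O (4:1), 0 °C
Reagents that add atoms: water, O
Why: Bromonium transfer from NBS to the electron-rich furan and capture by water give a 2,5-dioxygenated dihydrofuran that loses HBr and unfolds to the Z-configured 4-keto-2-enal 12, whose former furan carbons are now C1–C4. The C5 hydroxyl then adds to the C1 aldehyde and forms the O5–C1 bond, which makes the overall process an Achmatowicz rearrangement of a 2-furyl carbinol. The single new ring closes in the 6-exo-trig mode, a closure open only to the cis enal, so C2=C3 is held Z inside the ring. The one new stereocentre, C1, is under thermodynamic control because the anomers equilibrate through 12, and the anomeric effect places the hydroxyl axial, trans to the equatorial C5 side chain. The step needs the furan to react before the C6=C7 alkene, which is secured by the far higher nucleophilicity of the heteroaromatic ring over an alkene flanked by two allylic C–O bonds and by using about one equivalent of NBS at 0 °C. The NaHCO3/NaOAc buffer takes up HBr so that the TES ether and the ionisable bis-allylic carbinol survive, and C5 keeps its configuration because none of its bonds is broken.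

**Step 8**
Reactants: 13 (2S,6R)-2-[(1E,3S,4R)-4-(tert-butyldimethylsilyloxy)-3-(triethylsilyloxy)hept-1-en-1-yl]-6-hydroxy-2H-pyran-3(6H)-one
Product: 14 tert-butyl (2S,6S)-6-[(1E,3S,4R)-4-(tert-butyldimethylsilyloxy)-3-(triethylsilyloxy)hept-1-en-1-yl]-5-oxo-5,6-dihydro-2H-pyran-2-yl carbonate (trans)
Conditions: Boc2O, 4-(dimethylamino)pyridine (DMAP, cat.), CH2Cl2, −78 °C
Reagents that add atoms: di-tert-butyl dicarbonate, CC(C)(C)OC(=O)OC(=O)OC(C)(C)C
Why: DMAP-catalysed carbonate formation on the equilibrating lactol, which at low temperature acylates mainly the axial hydroxyl of the trans anomer, the minor cis carbonate being removed by chromatography.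

**Step 9**
Reactants: 14 trans tert-butyl carbonate of the pyranone
Product: 15 (2S,6R)-2-[(1E,3S,4R)-4-(tert-butyldimethylsilyloxy)-3-(triethylsilyloxy)hept-1-en-1-yl]-6-(4-methoxybenzyloxy)-2H-pyran-3(6H)-one
Conditions: 4-MeOC6H4CH2OH, Pd2(dba)3·CHCl3 (2.5 mol %), PPh3 (10 mol %), CH2Cl2, 0 °C
Reagents that add atoms: 4-methoxybenzyl alcohol, COc1ccc(CO)cc1
Why: Tsuji–Trost-type glycosylation with zerovalent palladium, in which ionisation of the allylic carbonate and attack of the alcohol both occur anti to the metal, so the PMB acetal forms with net retention and at C1, the terminus that restores the enone.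

**Step 10**
Reactants: 15 PMB pyranone acetal
Product: 16 (2S,3R,6R)-2-[(1E,3S,4R)-4-(tert-butyldimethylsilyloxy)-3-(triethylsilyloxy)hept-1-en-1-yl]-6-(4-methoxybenzyloxy)-3,6-dihydro-2H-pyran-3-ol
Conditions: NaBH4, CeCl3·7H2O, MeOH/CH2Cl2, −78 °C
Reagents that add atoms: none
Why: Luche 1,2-reduction in which hydride approaches the C4 carbonyl of the half-chair anti to the axial C1 alkoxy group and gives the equatorial 4R alcohol, trans to the C5 side chain, as established for 2,6-trans-6-alkoxypyran-3-ones.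

**Step 11**
Reactants: 16 4R allylic alcohol
Product: 17 (2S,3S,6R)-2-[(1E,3S,4R)-4-(tert-butyldimethylsilyloxy)-3-(triethylsilyloxy)hept-1-en-1-yl]-6-(4-methoxybenzyloxy)-3,6-dihydro-2H-pyran-3-yl acetate
Conditions: AcOH, PPh3, DIAD, toluene, 0 °C → rt
Reagents that add atoms: acetic acid, CC(=O)O
Why: Mitsunobu esterification, in which SN2 displacement of the C4 oxyphosphonium ion by acetate inverts 4R to the 4S acetate of the target (cis to the C5 side chain) in one operation, a known way to invert C4 of 2,3-unsaturated pyranosides.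

**Step 12**
Reactants: 17 4S acetate
Product: 18 (2S,3S,6R)-2-[(1E,3S,4R)-4-(tert-butyldimethylsilyloxy)-3-hydroxyhept-1-en-1-yl]-6-(4-methoxybenzyloxy)-3,6-dihydro-2H-pyran-3-yl acetate
Conditions: HF·pyridine, pyridine, THF, 0 °C
Reagents that add atoms: none
Why: Rate-selective fluoride desilylation, since in pyridine-buffered HF the TES ether is cleaved far faster than the hindered TBS ether while acetal, allylic acetate and alkenes are inert.

**Step 13**
Reactants: 18 C8 allylic alcohol
Product: 19 (2R,3S,6R)-2-{(2S,3R)-3-[(1S,2R)-2-(tert-butyldimethylsilyloxy)-1-hydroxypentyl]oxiran-2-yl}-6-(4-methoxybenzyloxy)-3,6-dihydro-2H-pyran-3-yl acetate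
Conditions: Ti(OiPr)4 (0.2 equiv), D-(−)-diisopropyl tartrate (0.24 equiv), t-BuOOH (decane), 4 Å MS, CH2Cl2, −20 °C
Reagents that add atoms: tert-butyl hydroperoxide, CC(C)(C)OO
Why: Katsuki–Sharpless epoxidation directed by the only free allylic hydroxyl, so the ring alkene is untouched, with D-(−)-DIPT selecting the alkene face that gives the 6,7-configuration of the target and the 8S carbinol being the fast-reacting partner of this tartrate in the kinetic-resolution sense, so reagent and substrate reinforce each other and the E alkene gives the trans oxirane anti to the C8 hydroxyl.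

**Step 14**
Reactants: 19 epoxy alcohol
Product: 20 (2R,3S,6R)-2-{(2R,3S)-3-[(2R)-2-(tert-butyldimethylsilyloxy)pentanoyl]oxiran-2-yl}-6-(4-methoxybenzyloxy)-3,6-dihydro-2H-pyran-3-yl acetate
Conditions: Dess–Martin periodinane, NaHCO3, CH2Cl2, 0 °C → rt
Reagents that add atoms: none
Why: Dess–Martin oxidation under bicarbonate buffering turns the temporary C8 carbinol into the ketone without epimerising C7 or C9 and without opening the oxirane.

**Step 15**
Reactants: 20 epoxy ketone
Product: 21 (2R,3S,6R)-2-{(2R,3S)-3-[(2R)-2-hydroxypentanoyl]oxiran-2-yl}-6-(4-methoxybenzyloxy)-3,6-dihydro-2H-pyran-3-yl acetate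
Conditions: Bu4NF/AcOH (1:1), THF, 0 °C
Reagents that add atoms: none
Why: Acetic-acid-buffered fluoride desilylation, fast for an α-keto silyl ether and close to neutral, so C9 is not epimerised and acetate, acetal and epoxy ketone persist.

**Step 16**
Reactants: 21 α-hydroxy ketone
Product: 22 (2R,3S,6R)-2-{(2R,3S)-3-[(2R)-2-acetoxypentanoyl]oxiran-2-yl}-6-(4-methoxybenzyloxy)-3,6-dihydro-2H-pyran-3-yl acetate
Conditions: Ac2O, pyridine, DMAP (cat.), CH2Cl2, 0 °C
Reagents that add atoms: acetic anhydride, CC(=O)OC(C)=O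
Why: Standard acetylation of the only free hydroxyl under mild base at low temperature, with retention at C9.

**Step 17**
Reactants: 22 diacetate PMB acetal
Product: 23 (2R,3S,6R)-2-{(2R,3S)-3-[(2R)-2-acetoxypentanoyl]oxiran-2-yl}-6-hydroxy-3,6-dihydro-2H-pyran-3-yl acetate
Conditions: DDQ, CH2Cl2/pH 7 phosphate buffer (10:1), 0 °C → rt
Reagents that add atoms: none
Why: Oxidative PMB cleavage, in which DDQ abstracts the benzylic hydride, water hydrolyses the oxocarbenium ion to 4-methoxybenzaldehyde and the lactol, and the neutral buffer spares epoxy ketone and acetates.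

**Step 18**
Reactants: 23 lactol
Product: 25 (2Z,4S,5R,6R,7S,9R)-4,9-diacetoxy-6,7-epoxy-5-hydroxy-8-oxododec-2-enoic acid, via Z-hydroxy-enal 24 (not isolated)
Conditions: NaClO2, NaH2PO4, 2-methyl-2-butene, t-BuOH/H2O, 0 °C; extraction near pH 4 at 0 °C
Reagents that add atoms: sodium chlorite, [Na+].[O-]Cl=O
Why: Pinnick oxidation of a lactol through its ring-opened tautomer, in which hydroxy-enal 24 adds chlorous acid and fragments to the acid, so the temporary O5–C1 bond stays broken, the C5 hydroxyl is freed and the Z alkene, epoxy ketone and acetates are untouched at this pH, while the cold work-up limits relactonisation and O4-to-O5 acetyl shift.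

**Compound list**
1 | (R)-2-hydroxypentanoic acid | CCC[C@@H](O)C(=O)O | starting material
2 | (2R)-2-hydroxy-N-methoxy-N-methylpentanamide | CCC[C@@H](O)C(=O)N(C)OC | intermediate
3 | (2R)-2-(tert-butyldimethylsilyloxy)-N-methoxy-N-methylpentanamide | CCC[C@@H](O[Si](C)(C)C(C)(C)C)C(=O)N(C)OC | intermediate
4 | ethynylmagnesium bromide | C#C[Mg]Br | starting material
5 | (4R)-4-(tert-butyldimethylsilyloxy)hept-1-yn-3-one | CCC[C@@H](O[Si](C)(C)C(C)(C)C)C(=O)C#C | intermediate
6 | (3S,4R)-4-(tert-butyldimethylsilyloxy)hept-1-yn-3-ol | CCC[C@@H](O[Si](C)(C)C(C)(C)C)[C@@H](O)C#C | intermediate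
7 | (3S,4R)-4-(tert-butyldimethylsilyloxy)-3-(triethylsilyloxy)hept-1-yne | CCC[C@@H](O[Si](C)(C)C(C)(C)C)[C@@H](O[Si](CC)(CC)CC)C#C | intermediate
8 | furan-2-carbaldehyde (furfural) | O=Cc1ccco1 | starting material
9 | dicyclohexyl[(1E,3S,4R)-4-(tert-butyldimethylsilyloxy)-3-(triethylsilyloxy)hept-1-en-1-yl]borane | CCC[C@@H](O[Si](C)(C)C(C)(C)C)[C@@H](O[Si](CC)(CC)CC)/C=C/B(C1CCCCC1)C1CCCCC1 | intermediate
10 | methyl[(1E,3S,4R)-4-(tert-butyldimethylsilyloxy)-3-(triethylsilyloxy)hept-1-en-1-yl]zinc | CCC[C@@H](O[Si](C)(C)C(C)(C)C)[C@@H](O[Si](CC)(CC)CC)/C=C/[Zn]C | intermediate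
11 | (1S,2E,4S,5R)-5-(tert-butyldimethylsilyloxy)-1-(furan-2-yl)-4-(triethylsilyloxy)oct-2-en-1-ol | CCC[C@@H](O[Si](C)(C)C(C)(C)C)[C@@H](O[Si](CC)(CC)CC)/C=C/[C@H](O)c1ccco1 | intermediate
12 | (2Z,5S,6E,8S,9R)-9-(tert-butyldimethylsilyloxy)-5-hydroxy-4-oxo-8-(triethylsilyloxy)dodeca-2,6-dienal | CCC[C@@H](O[Si](C)(C)C(C)(C)C)[C@@H](O[Si](CC)(CC)CC)/C=C/[C@H](O)C(=O)/C=C\C=O | intermediate
13 | (2S,6R)-2-[(1E,3S,4R)-4-(tert-butyldimethylsilyloxy)-3-(triethylsilyloxy)hept-1-en-1-yl]-6-hydroxy-2H-pyran-3(6H)-one (trans anomer) | CCC[C@@H](O[Si](C)(C)C(C)(C)C)[C@@H](O[Si](CC)(CC)CC)/C=C/[C@@H]1O[C@@H](O)C=CC1=O | intermediate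
14 | tert-butyl (2S,6S)-6-[(1E,3S,4R)-4-(tert-butyldimethylsilyloxy)-3-(triethylsilyloxy)hept-1-en-1-yl]-5-oxo-5,6-dihydro-2H-pyran-2-yl carbonate (trans) | CCC[C@@H](O[Si](C)(C)C(C)(C)C)[C@@H](O[Si](CC)(CC)CC)/C=C/[C@@H]1O[C@@H](OC(=O)OC(C)(C)C)C=CC1=O | intermediate
15 | (2S,6R)-2-[(1E,3S,4R)-4-(tert-butyldimethylsilyloxy)-3-(triethylsilyloxy)hept-1-en-1-yl]-6-(4-methoxybenzyloxy)-2H-pyran-3(6H)-one | CCC[C@@H](O[Si](C)(C)C(C)(C)C)[C@@H](O[Si](CC)(CC)CC)/C=C/[C@@H]1O[C@@H](OCc2ccc(OC)cc2)C=CC1=O | intermediate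
16 | (2S,3R,6R)-2-[(1E,3S,4R)-4-(tert-butyldimethylsilyloxy)-3-(triethylsilyloxy)hept-1-en-1-yl]-6-(4-methoxybenzyloxy)-3,6-dihydro-2H-pyran-3-ol | CCC[C@@H](O[Si](C)(C)C(C)(C)C)[C@@H](O[Si](CC)(CC)CC)/C=C/[C@@H]1O[C@@H](OCc2ccc(OC)cc2)C=C[C@H]1O | intermediate
17 | (2S,3S,6R)-2-[(1E,3S,4R)-4-(tert-butyldimethylsilyloxy)-3-(triethylsilyloxy)hept-1-en-1-yl]-6-(4-methoxybenzyloxy)-3,6-dihydro-2H-pyran-3-yl acetate | CCC[C@@H](O[Si](C)(C)C(C)(C)C)[C@@H](O[Si](CC)(CC)CC)/C=C/[C@@H]1O[C@@H](OCc2ccc(OC)cc2)C=C[C@@H]1OC(C)=O | intermediate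
18 | (2S,3S,6R)-2-[(1E,3S,4R)-4-(tert-butyldimethylsilyloxy)-3-hydroxyhept-1-en-1-yl]-6-(4-methoxybenzyloxy)-3,6-dihydro-2H-pyran-3-yl acetate | CCC[C@@H](O[Si](C)(C)C(C)(C)C)[C@@H](O)/C=C/[C@@H]1O[C@@H](OCc2ccc(OC)cc2)C=C[C@@H]1OC(C)=O | intermediate
19 | (2R,3S,6R)-2-{(2S,3R)-3-[(1S,2R)-2-(tert-butyldimethylsilyloxy)-1-hydroxypentyl]oxiran-2-yl}-6-(4-methoxybenzyloxy)-3,6-dihydro-2H-pyran-3-yl acetate | CCC[C@@H](O[Si](C)(C)C(C)(C)C)[C@@H](O)[C@H]1O[C@@H]1[C@@H]2O[C@@H](OCc3ccc(OC)cc3)C=C[C@@H]2OC(C)=O | intermediate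
20 | (2R,3S,6R)-2-{(2R,3S)-3-[(2R)-2-(tert-butyldimethylsilyloxy)pentanoyl]oxiran-2-yl}-6-(4-methoxybenzyloxy)-3,6-dihydro-2H-pyran-3-yl acetate | CCC[C@@H](O[Si](C)(C)C(C)(C)C)C(=O)[C@H]1O[C@@H]1[C@@H]2O[C@@H](OCc3ccc(OC)cc3)C=C[C@@H]2OC(C)=O | intermediate
21 | (2R,3S,6R)-2-{(2R,3S)-3-[(2R)-2-hydroxypentanoyl]oxiran-2-yl}-6-(4-methoxybenzyloxy)-3,6-dihydro-2H-pyran-3-yl acetate | CCC[C@@H](O)C(=O)[C@H]1O[C@@H]1[C@@H]2O[C@@H](OCc3ccc(OC)cc3)C=C[C@@H]2OC(C)=O | intermediate
22 | (2R,3S,6R)-2-{(2R,3S)-3-[(2R)-2-acetoxypentanoyl]oxiran-2-yl}-6-(4-methoxybenzyloxy)-3,6-dihydro-2H-pyran-3-yl acetate | CCC[C@@H](OC(C)=O)C(=O)[C@H]1O[C@@H]1[C@@H]2O[C@@H](OCc3ccc(OC)cc3)C=C[C@@H]2OC(C)=O | intermediate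
23 | (2R,3S,6R)-2-{(2R,3S)-3-[(2R)-2-acetoxypentanoyl]oxiran-2-yl}-6-hydroxy-3,6-dihydro-2H-pyran-3-yl acetate (trans anomer) | CCC[C@@H](OC(C)=O)C(=O)[C@H]1O[C@@H]1[C@@H]2O[C@@H](O)C=C[C@@H]2OC(C)=O | intermediate
24 | (2Z,4S,5R,6R,7S,9R)-4,9-diacetoxy-6,7-epoxy-5-hydroxy-8-oxododec-2-enal | CCC[C@@H](OC(C)=O)C(=O)[C@H]1O[C@@H]1[C@H](O)[C@H](/C=C\C=O)OC(C)=O | intermediate
25 | (2Z,4S,5R,6R,7S,9R)-4,9-diacetoxy-6,7-epoxy-5-hydroxy-8-oxododec-2-enoic acid (CNP0282306.1) | CCC[C@@H](OC(C)=O)C(=O)[C@H]1O[C@@H]1[C@H](O)[C@H](/C=C\C(=O)O)OC(C)=O | target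

**Step count**
Total steps: 18. Longest linear sequence: 18 steps, from 1 to 25. Compounds 4 and 8 are purchased.

**Steps most likely to fail**

1. Step 18.
   - The ring–chain equilibrium may lie so far on the lactol side that chlorite is consumed unproductively.
   - The Z-δ-hydroxy acid may close again to the lactone during acidic work-up.
   - The C4 acetyl group may wander to the freed O5.
   - The fallback leaves the direct oxidation of the open form and exits the ring at the lactone level. It sets out from 23, which is oxidised with MnO2 (CH2Cl2, rt) to the α,β-unsaturated δ-lactone F1.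
   - The ring is then opened hydrolytically with one equivalent of LiOH in THF/H2O at 0 °C. This relies on the much faster alkaline hydrolysis of δ-lactones compared with acyclic secondary acetates. The acid is liberated at about pH 4 (NaH2PO4) at 0 °C, which returns to the route at 25.

2. Step 6.
   - Hydroboration or boron-to-zinc exchange may be slow next to the two bulky silyl ethers.
   - Methyl transfer from zinc may compete.
   - Coordination of the furan oxygen to zinc may erode facial selectivity.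
   - The fallback builds C5–C6 at the alkyne level and sets C5 by reduction. It sets out from 7, which is deprotonated (n-BuLi, THF, −78 °C) and acylated with purchased N-methoxy-N-methylfuran-2-carboxamide to give the furyl ynone F2.
   - Midland reduction with B-isopinocampheyl-9-BBN made from (+)-α-pinene follows, with the alkynyl group as the small substituent, and gives the (1S)-propargylic alcohol F3.
   - Hydroxyl-directed trans-hydroalumination with NaAlH2(OCH2CH2OMe)2 (Et2O/THF, −20 → 0 °C, kept cold to avoid loss of the C8 silyloxy group as an allene) and protonolysis return to the route at 11.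

3. Step 13.
   - Oxygen transfer may be sluggish to an alkene flanked by two electron-withdrawing C–O bonds and a bulky C9 silyl ether.
   - Long exposure to the titanium alkoxide may cause acetal exchange or acetate transfer.
   - The fallback replaces the electrophilic, hydroxyl-directed epoxidation by a nucleophilic, reagent-controlled one. It sets out from 18, which is oxidised with MnO2 (CH2Cl2, rt) to the E-enone F4.
   - F4 is epoxidised with La(OiPr)3/(R)-BINOL/Ph3As=O (10 mol % each) and t-BuOOH (4 Å MS, THF, rt). The α-S, β-R sense known for E-enones with this ligand corresponds to 7S,6R. The non-conjugated ring alkene does not react. This returns to the route at 20 and bypasses 19.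

**Further compounds**
F1 | step 18 | (2R,3S)-2-{(2R,3S)-3-[(2R)-2-acetoxypentanoyl]oxiran-2-yl}-6-oxo-3,6-dihydro-2H-pyran-3-yl acetate | CCC[C@@H](OC(C)=O)C(=O)[C@H]1O[C@@H]1[C@@H]2OC(=O)C=C[C@@H]2OC(C)=O
F2 | step 6 | (4S,5R)-5-(tert-butyldimethylsilyloxy)-1-(furan-2-yl)-4-(triethylsilyloxy)oct-2-yn-1-one | CCC[C@@H](O[Si](C)(C)C(C)(C)C)[C@@H](O[Si](CC)(CC)CC)C#CC(=O)c1ccco1
F3 | step 6 | (1S,4S,5R)-5-(tert-butyldimethylsilyloxy)-1-(furan-2-yl)-4-(triethylsilyloxy)oct-2-yn-1-ol | CCC[C@@H](O[Si](C)(C)C(C)(C)C)[C@@H](O[Si](CC)(CC)CC)C#C[C@H](O)c1ccco1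
F4 | step 13 | (2S,3S,6R)-2-[(1E,4R)-4-(tert-butyldimethylsilyloxy)-3-oxohept-1-en-1-yl]-6-(4-methoxybenzyloxy)-3,6-dihydro-2H-pyran-3-yl acetate | CCC[C@@H](O[Si](C)(C)C(C)(C)C)C(=O)/C=C/[C@@H]1O[C@@H](OCc2ccc(OC)cc2)C=C[C@@H]1OC(C)=O
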